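## Retrosynthetic overview

1. The target comes from a ten-membered triol by selective acetylation of its primary allylic hydroxyl. The ring is the only one and is closed last, at C5–C6, by an intramolecular B-alkyl Suzuki–Miyaura coupling that carries in the E-olefin.
2. C10–C1 is made just before ring closure by Nozaki–Hiyama–Kishi coupling of a C6–C15 α-silyloxy aldehyde with a C1–C5 (2Z,5E)-iodo/bromo-diene; Felkin control sets C10.
3. The aldehyde comes from a cis-β-hydroxy-γ-lactone whose C7–C10 are the four carbons of D-malic acid. Hydroboration/Suzuki coupling finishes the side chain, and lactol formation plus Wittig methylenation adds C6.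
4. Key step: the C8–C11 bond and both the C8 and C11 stereocentres arise in a chelated dianionic Ireland–Claisen [3,3] rearrangement of bis-(Z)-crotyl D-malate, under control of the bought C9 carbinol.
5. The dihalodiene comes from mono-silylated but-2-yne-1,4-diol by trans-hydroalumination/iodination, propynylation and hydrozirconation/bromination.

Numbering used: ring carbons C1 (bears CH2OAc) to C10 (allylic carbinol); C11 is the side-chain methine. The target is (1Z,4E,8S,9R,10S,11R).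

Assumption: D-malic acid, (Z)-but-2-en-1-ol, 1-bromo-2-methylprop-1-ene, 4-(tert-butyldimethylsilyloxy)but-2-yn-1-ol and prop-1-ynylmagnesium bromide (THF solution) are taken as catalogue chemicals.

## Route

Step 1
Reactants: 1 (2R)-2-hydroxybutanedioic acid (D-malic acid); 2 (2Z)-but-2-en-1-ol
Product: 3 bis[(2Z)-but-2-en-1-yl] (2R)-2-hydroxybutanedioate
Conditions: 2 (2.5 equiv), TsOH·H2O (5 mol%), benzene, Dean–Stark, reflux
Reagents that add atoms: none
Why: Fischer esterification with azeotropic removal of water converts both carboxyl groups without touching the bought C9 carbinol stereocentre or the Z-olefins.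

Step 2
Reactants: 3 bis[(2Z)-but-2-en-1-yl] (2R)-2-hydroxybutanedioate
Product: 5 (2S,3R)-2-[(2R)-but-3-en-2-yl]-3-hydroxybutanedioic acid 4-[(2Z)-but-2-en-1-yl] ester, via dilithium alkoxide enolate 4 (not isolated)
Conditions: LiN(i-Pr)2 (2.3 equiv), THF, −78 °C → 25 °C; then 1 M HCl
Reagents that add atoms: lithium diisopropylamide, [Li+].CC(C)[N-]C(C)C
Why: Dianionic Ireland–Claisen [3,3]-sigmatropic rearrangement in which the lithium-chelated (Z)-enolate of the β-alkoxide ester reacts through a chair on the face anti to the ester group on C9 (the Fráter–Seebach sense), setting C8 as S, while the Z-crotyl geometry places its methyl axial and sets C11 as R as the C8–C11 bond forms.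

Step 3
Reactants: 5 (2S,3R)-2-[(2R)-but-3-en-2-yl]-3-hydroxybutanedioic acid 4-[(2Z)-but-2-en-1-yl] ester
Product: 7 (3S,4R)-3-[(2R)-but-3-en-2-yl]-4-hydroxyoxolan-2-one, via dihydroxy acid 6 (not isolated)
Conditions: LiBH4 (3 equiv), THF/MeOH, 0 → 25 °C; then 2 M HCl, 25 °C
Reagents that add atoms: none
Why: LiBH4 reduces the activated α-hydroxy ester but not the lithium carboxylate, and acidification lactonises the resulting 4-hydroxy acid (chemoselective ester reduction then γ-lactonisation), which differentiates C7 from C10 without moving any stereocentre.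

Step 4
Reactants: 7 (3S,4R)-3-[(2R)-but-3-en-2-yl]-4-hydroxyoxolan-2-one
Product: 8 (3S,4R)-3-[(2R)-but-3-en-2-yl]-4-{[tri(propan-2-yl)silyl]oxy}oxolan-2-one
Conditions: i-Pr3SiOSO2CF3, 2,6-lutidine, CH2Cl2, 0 → 25 °C
Reagents that add atoms: triisopropylsilyl trifluoromethanesulfonate, CC(C)[Si](C(C)C)(C(C)C)OS(=O)(=O)C(F)(F)F
Why: Silyl triflate silylation under weakly basic conditions avoids β-elimination of the β-hydroxy lactone, and the bulky silyl group later enforces non-chelated addition at C10 and resists 1,2-migration.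

Step 5
Reactants: 8 (3S,4R)-3-[(2R)-but-3-en-2-yl]-4-{[tri(propan-2-yl)silyl]oxy}oxolan-2-one; 9 1-bromo-2-methylprop-1-ene
Product: 11 (3S,4R)-3-[(2R)-6-methylhept-5-en-2-yl]-4-{[tri(propan-2-yl)silyl]oxy}oxolan-2-one, via alkylborane 10 (not isolated)
Conditions: 9-BBN (1.5 equiv), THF, 0 → 25 °C; then 9 (2 equiv), PdCl2(dppf) (5 mol%), AsPh3, Cs2CO3, DMF/H2O, 25 → 45 °C
Reagents that add atoms: 9-borabicyclo[3.3.1]nonane, [BH]1C2CCCC1CCC2
Why: Anti-Markovnikov hydroboration of the monosubstituted vinyl group followed by B-alkyl Suzuki–Miyaura coupling with the alkenyl bromide completes the 6-methylhept-5-en-2-yl side chain without affecting C11.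

Step 6
Reactants: 11 (3S,4R)-3-[(2R)-6-methylhept-5-en-2-yl]-4-{[tri(propan-2-yl)silyl]oxy}oxolan-2-one
Product: 12 (3S,4R)-3-[(2R)-6-methylhept-5-en-2-yl]-4-{[tri(propan-2-yl)silyl]oxy}oxolan-2-ol (lactol, both anomers)
Conditions: i-Bu2AlH (1.2 equiv), CH2Cl2, −78 °C
Reagents that add atoms: none
Why: Low-temperature i-Bu2AlH reduction stops at the tetrahedral aluminium lactolate (partial lactone reduction), bringing C7 to the aldehyde oxidation level.

Step 7
Reactants: 12 (3S,4R)-3-[(2R)-6-methylhept-5-en-2-yl]-4-{[tri(propan-2-yl)silyl]oxy}oxolan-2-ol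
Product: 13 (2R,3S)-3-[(2R)-6-methylhept-5-en-2-yl]-2-{[tri(propan-2-yl)silyl]oxy}pent-4-en-1-ol
Conditions: Ph3PCH3Br (3 equiv), KN(SiMe3)2 (2.8 equiv), THF, 0 °C; then 12, −20 → 25 °C
Reagents that add atoms: methyltriphenylphosphonium bromide, C[P+](c1ccccc1)(c1ccccc1)c1ccccc1.[Br-]
Why: Wittig methylenation of the open hydroxy-aldehyde tautomer installs C6 as a terminal vinyl group and releases the C10 primary alcohol, the non-stabilised ylide adding faster than enolisation at C8.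

Step 8
Reactants: 13 (2R,3S)-3-[(2R)-6-methylhept-5-en-2-yl]-2-{[tri(propan-2-yl)silyl]oxy}pent-4-en-1-ol
Product: 14 (2R,3S)-3-[(2R)-6-methylhept-5-en-2-yl]-2-{[tri(propan-2-yl)silyl]oxy}pent-4-enal
Conditions: Dess–Martin periodinane, pyridine, CH2Cl2, 0 → 25 °C
Reagents that add atoms: none
Why: Dess–Martin oxidation under buffered neutral conditions gives the α-silyloxy aldehyde without epimerising C9.

Step 9
Reactants: 15 4-{[tert-butyl(dimethyl)silyl]oxy}but-2-yn-1-ol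
Product: 17 (2Z)-4-{[tert-butyl(dimethyl)silyl]oxy}-3-iodobut-2-en-1-ol, via sodium alkenylalanate 16 (not isolated)
Conditions: NaAlH2(OCH2CH2OCH3)2 (1.6 equiv), THF, 0 → 25 °C; then I2, THF, −78 °C
Reagents that add atoms: sodium bis(2-methoxyethoxy)aluminium dihydride, [Na+].COCCO[AlH2-]OCCOC; iodine, [I][I]
Why: Hydroxyl-directed trans-hydroalumination places aluminium on the distal alkyne carbon and iodinolysis with retention gives the Z-alkenyl iodide whose iodine is cis to the CH2OH arm (the future C3), which fixes the later C1=C2 geometry.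

Step 10
Reactants: 17 (2Z)-4-{[tert-butyl(dimethyl)silyl]oxy}-3-iodobut-2-en-1-ol
Product: 18 {[(2Z)-4-bromo-2-iodobut-2-en-1-yl]oxy}(tert-butyl)dimethylsilane
Conditions: CBr4, PPh3, CH2Cl2, 0 °C
Reagents that add atoms: carbon tetrabromide, BrC(Br)(Br)Br
Why: Appel bromination converts the primary allylic alcohol into the bromide under neutral conditions that leave the alkenyl iodide and the olefin geometry intact.

Step 11
Reactants: 18 {[(2Z)-4-bromo-2-iodobut-2-en-1-yl]oxy}(tert-butyl)dimethylsilane; 19 bromido(prop-1-yn-1-yl)magnesium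
Product: 20 tert-butyl{[(2Z)-2-iodohept-2-en-5-yn-1-yl]oxy}dimethylsilane
Conditions: CuI (10 mol%), THF, 0 → 25 °C
Reagents that add atoms: none
Why: Copper-catalysed SN2 coupling of the alkynyl Grignard reagent with the primary allylic bromide builds the skipped enyne (C3–C4 bond) without touching the alkenyl iodide.

Step 12
Reactants: 20 tert-butyl{[(2Z)-2-iodohept-2-en-5-yn-1-yl]oxy}dimethylsilane
Product: 22 {[(2Z,5E)-6-bromo-2-iodohepta-2,5-dien-1-yl]oxy}(tert-butyl)dimethylsilane, via alkenylzirconocene chloride 21 (not isolated)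
Conditions: Cp2Zr(H)Cl (2 equiv), THF, 25 → 40 °C; then N-bromosuccinimide, 0 °C
Reagents that add atoms: chloridohydridozirconocene, Cl[ZrH](C1C=CC=C1)C1C=CC=C1; N-bromosuccinimide, O=C1CCC(=O)N1Br
Why: Hydrozirconation adds Zr–H syn with zirconium on the less hindered methyl-bearing alkyne carbon (excess reagent equilibrates the regioisomers) and bromodezirconation proceeds with retention, giving the E-configured 2-bromo-2-alkene.

Step 13
Reactants: 14 (2R,3S)-3-[(2R)-6-methylhept-5-en-2-yl]-2-{[tri(propan-2-yl)silyl]oxy}pent-4-enal; 22 {[(2Z,5E)-6-bromo-2-iodohepta-2,5-dien-1-yl]oxy}(tert-butyl)dimethylsilane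
Product: 23 (3S,4R,5S,6Z,9E)-10-bromo-6-({[tert-butyl(dimethyl)silyl]oxy}methyl)-3-[(2R)-6-methylhept-5-en-2-yl]-4-{[tri(propan-2-yl)silyl]oxy}undeca-1,6,9-trien-5-ol
Conditions: 22 (1.5 equiv), CrCl2 (6 equiv), NiCl2 (1 mol%), DMSO/THF, 25 °C
Reagents that add atoms: none
Why: Nozaki–Hiyama–Kishi coupling in which nickel activates the alkenyl iodide in preference to the alkenyl bromide and the alkenylchromium adds to the aldehyde under Felkin–Anh (non-chelation) control anti to the bulky silyloxy group, forming C10–C1 with retention of the Z geometry and setting C10 as S.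

Step 14
Reactants: 23 (3S,4R,5S,6Z,9E)-10-bromo-6-({[tert-butyl(dimethyl)silyl]oxy}methyl)-3-[(2R)-6-methylhept-5-en-2-yl]-4-{[tri(propan-2-yl)silyl]oxy}undeca-1,6,9-trien-5-ol
Product: 25 tert-butyl({(1Z,4E,8S,9R,10S)-10-hydroxy-5-methyl-8-[(2R)-6-methylhept-5-en-2-yl]-9-{[tri(propan-2-yl)silyl]oxy}cyclodeca-1,4-dien-1-yl}methoxy)dimethylsilane, via alkylborane 24 (not isolated)
Conditions: 9-BBN (3 equiv), THF, 25 °C; then slow addition to PdCl2(dppf) (15 mol%), AsPh3, Cs2CO3, DMF/THF/H2O, 0.002 M, 50 °C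
Reagents that add atoms: 9-borabicyclo[3.3.1]nonane, [BH]1C2CCCC1CCC2
Why: Selective hydroboration of the only monosubstituted alkene followed by intramolecular B-alkyl Suzuki–Miyaura coupling with the alkenyl bromide under high dilution closes the ten-membered ring at C5–C6 with retention of the E geometry.

Step 15
Reactants: 25 tert-butyl({(1Z,4E,8S,9R,10S)-10-hydroxy-5-methyl-8-[(2R)-6-methylhept-5-en-2-yl]-9-{[tri(propan-2-yl)silyl]oxy}cyclodeca-1,4-dien-1-yl}methoxy)dimethylsilane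
Product: 26 (1Z,4E,8S,9R,10S)-1-(hydroxymethyl)-5-methyl-8-[(2R)-6-methylhept-5-en-2-yl]cyclodeca-1,4-diene-9,10-diol
Conditions: Bu4NF (4 equiv), THF, 25 → 40 °C
Reagents that add atoms: none
Why: Fluoride-mediated desilylation removes both silyl ethers in one operation and touches no stereocentre or olefin.

Step 16
Reactants: 26 (1Z,4E,8S,9R,10S)-1-(hydroxymethyl)-5-methyl-8-[(2R)-6-methylhept-5-en-2-yl]cyclodeca-1,4-diene-9,10-diol
Product: 27 [(1Z,4E,8S,9R,10S)-9,10-dihydroxy-5-methyl-8-[(2R)-6-methylhept-5-en-2-yl]cyclodeca-1,4-dien-1-yl]methyl acetate (CNP0271046.2)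
Conditions: AcCl (1.05 equiv), 2,4,6-collidine, CH2Cl2, −78 °C
Reagents that add atoms: acetyl chloride, CC(=O)Cl
Why: Kinetically selective acylation, since the unhindered primary allylic hydroxyl reacts far faster at −78 °C than the two flanked secondary hydroxyls.

## Compound list

1 | (2R)-2-hydroxybutanedioic acid (D-malic acid) | OC(=O)C[C@@H](O)C(=O)O | starting material
2 | (2Z)-but-2-en-1-ol | C/C=C\CO | starting material
3 | bis[(2Z)-but-2-en-1-yl] (2R)-2-hydroxybutanedioate | C/C=C\COC(=O)C[C@@H](O)C(=O)OC/C=C\C | intermediate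
4 | dilithium salt of 3: C9 alkoxide plus chelated (Z)-ester enolate across C8=C7 | [Li+].[Li+].C/C=C\COC(=O)[C@H]([O-])/C=C(\[O-])OC/C=C\C | intermediate
5 | (2S,3R)-2-[(2R)-but-3-en-2-yl]-3-hydroxybutanedioic acid 4-[(2Z)-but-2-en-1-yl] ester | OC(=O)[C@@H]([C@H](C)C=C)[C@@H](O)C(=O)OC/C=C\C | intermediate
6 | (2S,3R)-2-[(2R)-but-3-en-2-yl]-3,4-dihydroxybutanoic acid | OC(=O)[C@@H]([C@H](C)C=C)[C@@H](O)CO | intermediate
7 | (3S,4R)-3-[(2R)-but-3-en-2-yl]-4-hydroxyoxolan-2-one (3,4-cis) | O=C1[C@@H]([C@H](C)C=C)[C@@H](O)CO1 | intermediate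
8 | (3S,4R)-3-[(2R)-but-3-en-2-yl]-4-{[tri(propan-2-yl)silyl]oxy}oxolan-2-one | O=C1[C@@H]([C@H](C)C=C)[C@@H](O[Si](C(C)C)(C(C)C)C(C)C)CO1 | intermediate
9 | 1-bromo-2-methylprop-1-ene | CC(C)=CBr | starting material
10 | (3S,4R)-3-[(2R)-4-(9-borabicyclo[3.3.1]nonan-9-yl)butan-2-yl]-4-{[tri(propan-2-yl)silyl]oxy}oxolan-2-one | O=C1[C@@H]([C@H](C)CCB2C3CCCC2CCC3)[C@@H](O[Si](C(C)C)(C(C)C)C(C)C)CO1 | intermediate
11 | (3S,4R)-3-[(2R)-6-methylhept-5-en-2-yl]-4-{[tri(propan-2-yl)silyl]oxy}oxolan-2-one | O=C1[C@@H]([C@H](C)CCC=C(C)C)[C@@H](O[Si](C(C)C)(C(C)C)C(C)C)CO1 | intermediate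
12 | (3S,4R)-3-[(2R)-6-methylhept-5-en-2-yl]-4-{[tri(propan-2-yl)silyl]oxy}oxolan-2-ol (lactol, both anomers) | OC1[C@@H]([C@H](C)CCC=C(C)C)[C@@H](O[Si](C(C)C)(C(C)C)C(C)C)CO1 | intermediate
13 | (2R,3S)-3-[(2R)-6-methylhept-5-en-2-yl]-2-{[tri(propan-2-yl)silyl]oxy}pent-4-en-1-ol | C=C[C@@H]([C@H](C)CCC=C(C)C)[C@@H](O[Si](C(C)C)(C(C)C)C(C)C)CO | intermediate
14 | (2R,3S)-3-[(2R)-6-methylhept-5-en-2-yl]-2-{[tri(propan-2-yl)silyl]oxy}pent-4-enal | C=C[C@@H]([C@H](C)CCC=C(C)C)[C@@H](O[Si](C(C)C)(C(C)C)C(C)C)C=O | intermediate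
15 | 4-{[tert-butyl(dimethyl)silyl]oxy}but-2-yn-1-ol | OCC#CCO[Si](C)(C)C(C)(C)C | starting material
16 | sodium 2,2-bis(2-methoxyethoxy)-3-({[tert-butyl(dimethyl)silyl]oxy}methyl)-2,5-dihydro-1,2-oxaluminol-2-uide (cyclic alkenylalanate) | [Na+].COCCO[Al-]1(OCCOC)OCC=C1CO[Si](C)(C)C(C)(C)C | intermediate
17 | (2Z)-4-{[tert-butyl(dimethyl)silyl]oxy}-3-iodobut-2-en-1-ol | OC/C=C(\I)CO[Si](C)(C)C(C)(C)C | intermediate
18 | {[(2Z)-4-bromo-2-iodobut-2-en-1-yl]oxy}(tert-butyl)dimethylsilane | BrC/C=C(\I)CO[Si](C)(C)C(C)(C)C | intermediate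
19 | bromido(prop-1-yn-1-yl)magnesium | CC#C[Mg]Br | starting material
20 | tert-butyl{[(2Z)-2-iodohept-2-en-5-yn-1-yl]oxy}dimethylsilane | CC#CC/C=C(\I)CO[Si](C)(C)C(C)(C)C | intermediate
21 | chloridobis(cyclopentadienyl)[(2E,5Z)-7-{[tert-butyl(dimethyl)silyl]oxy}-6-iodohepta-2,5-dien-2-yl]zirconium | CC(C)(C)[Si](C)(C)OC/C([I])=C/C/C=C(\C)[Zr](Cl)(C1C=CC=C1)C1C=CC=C1 | intermediate
22 | {[(2Z,5E)-6-bromo-2-iodohepta-2,5-dien-1-yl]oxy}(tert-butyl)dimethylsilane | CC(C)(C)[Si](C)(C)OC/C([I])=C/C/C=C(\C)Br | intermediate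
23 | (3S,4R,5S,6Z,9E)-10-bromo-6-({[tert-butyl(dimethyl)silyl]oxy}methyl)-3-[(2R)-6-methylhept-5-en-2-yl]-4-{[tri(propan-2-yl)silyl]oxy}undeca-1,6,9-trien-5-ol | C=C[C@@H]([C@H](C)CCC=C(C)C)[C@@H](O[Si](C(C)C)(C(C)C)C(C)C)[C@@H](O)/C(CO[Si](C)(C)C(C)(C)C)=C\C/C=C(\C)Br | intermediate
24 | B-alkyl borane from 23: 9-borabicyclo[3.3.1]nonan-9-yl on the terminal carbon of the former vinyl group, otherwise as 23 | B1(CC[C@@H]([C@H](C)CCC=C(C)C)[C@@H](O[Si](C(C)C)(C(C)C)C(C)C)[C@@H](O)/C(CO[Si](C)(C)C(C)(C)C)=C\C/C=C(\C)Br)C2CCCC1CCC2 | intermediate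
25 | tert-butyl({(1Z,4E,8S,9R,10S)-10-hydroxy-5-methyl-8-[(2R)-6-methylhept-5-en-2-yl]-9-{[tri(propan-2-yl)silyl]oxy}cyclodeca-1,4-dien-1-yl}methoxy)dimethylsilane | CC(C)(C)[Si](C)(C)OC/C1=C/C/C=C(\C)CC[C@@H]([C@H](C)CCC=C(C)C)[C@@H](O[Si](C(C)C)(C(C)C)C(C)C)[C@H]1O | intermediate
26 | (1Z,4E,8S,9R,10S)-1-(hydroxymethyl)-5-methyl-8-[(2R)-6-methylhept-5-en-2-yl]cyclodeca-1,4-diene-9,10-diol | OC/C1=C/C/C=C(\C)CC[C@@H]([C@H](C)CCC=C(C)C)[C@@H](O)[C@H]1O | intermediate
27 | [(1Z,4E,8S,9R,10S)-9,10-dihydroxy-5-methyl-8-[(2R)-6-methylhept-5-en-2-yl]cyclodeca-1,4-dien-1-yl]methyl acetate (CNP0271046.2) | CC(=O)OC/C1=C/C/C=C(\C)CC[C@@H]([C@H](C)CCC=C(C)C)[C@@H](O)[C@H]1O | target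

## Step count and risks

Total step count: 16 (steps 1–8 and 13–16 in the malic acid line, steps 9–12 for the dihalodiene).
Longest linear sequence: 12 steps (1–8, then 13–16).

Most likely to fail, first: step 2, the dianionic Ireland–Claisen rearrangement. The dianion may decompose on warming, or chelate control may be eroded on this substrate. The fallback sets out from 1 and carries the C9/C10 diol as an acetonide, so that an ordinary silyl ketene acetal Ireland–Claisen rearrangement can be used. Reduce 1 with BH3·SMe2/B(OMe)3 to (2R)-butane-1,2,4-triol F1. Ketalise with acetone and TsOH to 2-[(4R)-2,2-dimethyl-1,3-dioxolan-4-yl]ethan-1-ol F2. Oxidise with TEMPO, NaOCl and NaClO2 to [(4R)-2,2-dimethyl-1,3-dioxolan-4-yl]acetic acid F3. Esterify with (2E)-but-2-en-1-ol (DCC, DMAP) to (2E)-but-2-en-1-yl [(4R)-2,2-dimethyl-1,3-dioxolan-4-yl]acetate F4. Rearrange with LiN(i-Pr)2 and Me3SiCl in THF, −78 → 25 °C, to (2S,3R)-2-[(4R)-2,2-dimethyl-1,3-dioxolan-4-yl]-3-methylpent-4-enoic acid F5. Here the kinetic E(O)-enolate paired with the E-crotyl ester gives the same anti C8/C11 relationship through a chair, and the dioxolane directs attack anti to its C–O bond. Aqueous HCl in THF then removes the acetonide and lactonises, coming back to the route at 7.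

Second: step 13, the Nozaki–Hiyama–Kishi coupling. The Felkin preference of chromium reagents for α-silyloxy aldehydes is often modest, so the C10 epimer ratio may be poor. The fallback sets out from 23 (either epimer or the mixture) and sets C10 by a chelation-controlled reduction instead of by the C–C bond formation. Oxidise with Dess–Martin periodinane to (3S,4R,6Z,9E)-10-bromo-6-({[tert-butyl(dimethyl)silyl]oxy}methyl)-3-[(2R)-6-methylhept-5-en-2-yl]-4-{[tri(propan-2-yl)silyl]oxy}undeca-1,6,9-trien-5-one F6. Remove both silyl groups with HF·pyridine to give (3S,4R,6Z,9E)-10-bromo-4-hydroxy-6-(hydroxymethyl)-3-[(2R)-6-methylhept-5-en-2-yl]undeca-1,6,9-trien-5-one F7. Reduce with Zn(BH4)2 in Et2O at −20 °C, where the zinc chelate between the C9 hydroxyl and the carbonyl delivers hydride to give the anti diol, (3S,4R,5S,6Z,9E)-10-bromo-6-(hydroxymethyl)-3-[(2R)-6-methylhept-5-en-2-yl]undeca-1,6,9-triene-4,5-diol F8. Running the hydroboration/Suzuki macrocyclisation of step 14 on F8 (extra 9-BBN for the free hydroxyls) comes back to the route at 26.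

Third: step 14, the B-alkyl Suzuki macrocyclisation. Closing a strained (1Z,4E)-cyclodecadiene may lose out to oligomerisation or protodeboronation. The fallback sets out from 15 and 13 and reverses the order of the two couplings, so that the ring is closed at C10–C1 instead. Repeat steps 9–12 on 15 with the halogen sources exchanged (N-bromosuccinimide on the alanate, I2 on the alkenylzirconium). This gives in turn (2Z)-3-bromo-4-{[tert-butyl(dimethyl)silyl]oxy}but-2-en-1-ol F9, {[(2Z)-2,4-dibromobut-2-en-1-yl]oxy}(tert-butyl)dimethylsilane F10, {[(2Z)-2-bromohept-2-en-5-yn-1-yl]oxy}(tert-butyl)dimethylsilane F11 (from F10 and 19 with CuI) and {[(2Z,5E)-2-bromo-6-iodohepta-2,5-dien-1-yl]oxy}(tert-butyl)dimethylsilane F12. Hydroborate 13 with 9-BBN and couple intermolecularly at the alkenyl iodide of F12 (PdCl2(dppf), AsPh3, Cs2CO3; the iodide reacts before the bromide) to give (2R,3S,6E,9Z)-10-bromo-11-{[tert-butyl(dimethyl)silyl]oxy}-6-methyl-3-[(2R)-6-methylhept-5-en-2-yl]-2-{[tri(propan-2-yl)silyl]oxy}undeca-6,9-dien-1-ol F13. Oxidise with Dess–Martin periodinane to (2R,3S,6E,9Z)-10-bromo-11-{[tert-butyl(dimethyl)silyl]oxy}-6-methyl-3-[(2R)-6-methylhept-5-en-2-yl]-2-{[tri(propan-2-yl)silyl]oxy}undeca-6,9-dienal F14. An intramolecular Nozaki–Hiyama–Kishi reaction (CrCl2, NiCl2 cat., DMSO/THF, high dilution, 50 °C) then forms C10–C1 and comes back to the route at 25.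

## Further compounds

F1 | step 2 | (2R)-butane-1,2,4-triol | OCC[C@@H](O)CO
F2 | step 2 | 2-[(4R)-2,2-dimethyl-1,3-dioxolan-4-yl]ethan-1-ol | OCC[C@@H]1COC(C)(C)O1
F3 | step 2 | [(4R)-2,2-dimethyl-1,3-dioxolan-4-yl]acetic acid | OC(=O)C[C@@H]1COC(C)(C)O1
F4 | step 2 | (2E)-but-2-en-1-yl [(4R)-2,2-dimethyl-1,3-dioxolan-4-yl]acetate | C/C=C/COC(=O)C[C@@H]1COC(C)(C)O1
F5 | step 2 | (2S,3R)-2-[(4R)-2,2-dimethyl-1,3-dioxolan-4-yl]-3-methylpent-4-enoic acid | OC(=O)[C@@H]([C@H](C)C=C)[C@@H]1COC(C)(C)O1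
F6 | step 13 | (3S,4R,6Z,9E)-10-bromo-6-({[tert-butyl(dimethyl)silyl]oxy}methyl)-3-[(2R)-6-methylhept-5-en-2-yl]-4-{[tri(propan-2-yl)silyl]oxy}undeca-1,6,9-trien-5-one | C=C[C@@H]([C@H](C)CCC=C(C)C)[C@@H](O[Si](C(C)C)(C(C)C)C(C)C)C(=O)/C(CO[Si](C)(C)C(C)(C)C)=C\C/C=C(\C)Br
F7 | step 13 | (3S,4R,6Z,9E)-10-bromo-4-hydroxy-6-(hydroxymethyl)-3-[(2R)-6-methylhept-5-en-2-yl]undeca-1,6,9-trien-5-one | C=C[C@@H]([C@H](C)CCC=C(C)C)[C@@H](O)C(=O)/C(CO)=C\C/C=C(\C)Br
F8 | step 13 | (3S,4R,5S,6Z,9E)-10-bromo-6-(hydroxymethyl)-3-[(2R)-6-methylhept-5-en-2-yl]undeca-1,6,9-triene-4,5-diol | C=C[C@@H]([C@H](C)CCC=C(C)C)[C@@H](O)[C@@H](O)/C(CO)=C\C/C=C(\C)Br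
F9 | step 14 | (2Z)-3-bromo-4-{[tert-butyl(dimethyl)silyl]oxy}but-2-en-1-ol | OC/C=C(\Br)CO[Si](C)(C)C(C)(C)C
F10 | step 14 | {[(2Z)-2,4-dibromobut-2-en-1-yl]oxy}(tert-butyl)dimethylsilane | BrC/C=C(\Br)CO[Si](C)(C)C(C)(C)C
F11 | step 14 | {[(2Z)-2-bromohept-2-en-5-yn-1-yl]oxy}(tert-butyl)dimethylsilane | CC#CC/C=C(\Br)CO[Si](C)(C)C(C)(C)C
F12 | step 14 | {[(2Z,5E)-2-bromo-6-iodohepta-2,5-dien-1-yl]oxy}(tert-butyl)dimethylsilane | CC(C)(C)[Si](C)(C)OC/C(Br)=C/C/C=C(\C)[I]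
F13 | step 14 | (2R,3S,6E,9Z)-10-bromo-11-{[tert-butyl(dimethyl)silyl]oxy}-6-methyl-3-[(2R)-6-methylhept-5-en-2-yl]-2-{[tri(propan-2-yl)silyl]oxy}undeca-6,9-dien-1-ol | CC(C)(C)[Si](C)(C)OC/C(Br)=C/C/C=C(\C)CC[C@@H]([C@H](C)CCC=C(C)C)[C@@H](O[Si](C(C)C)(C(C)C)C(C)C)CO
F14 | step 14 | (2R,3S,6E,9Z)-10-bromo-11-{[tert-butyl(dimethyl)silyl]oxy}-6-methyl-3-[(2R)-6-methylhept-5-en-2-yl]-2-{[tri(propan-2-yl)silyl]oxy}undeca-6,9-dienal | CC(C)(C)[Si](C)(C)OC/C(Br)=C/C/C=C(\C)CC[C@@H]([C@H](C)CCC=C(C)C)[C@@H](O[Si](C(C)C)(C(C)C)C(C)C)C=O
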